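The trap here is to take the top reading of intermediate for the peak: 98% comes from the noon run and carries a scatter of 2 percentage points. Reckon it instead, as I do here.

common to all: substrate 0.20 M

|  | coupling partner | solid second reagent | remark | time |
|---|---|---|---|---|
| midnight | 1.2 equiv | 2.5 equiv | the very flask that is asked about, followed so far |  |
| noon | 1.2 equiv | 3.8 equiv | run made earlier |  |
| flask | 1.20 equiv | 2.50 equiv |  | 1.5 h |

- midnight (time / min: intermediate / %, product / %, substrate / %): 0.500: 89, 0, 13; 1.00: 96, 4, 3; 2.00: 93, 3, 0; 5.00: 93, 4, 1; 10.0: 86, 15, 1; 20.0: 79, 24, 0; 50.0: 45, 53, 0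
- noon (time / min: intermediate / %, product / %, substrate / %): 0.500: 92, 1, 6; 1.00: 96, 3, 5; 2.00: 98, 3, 1; 4.00: 97, 4, 2; 8.00: 94, 8, 0; 20.0: 78, 18, 0; 40.0: 58, 41, 0

(each reading ± 2 percentage points)

- time up to 1.5 h at which intermediate stands highest, in min
- the amount of intermediate, in percent of the substrate charged, at that time

- at the start none of the solid second reagent is in solution
- a reading or a percentage of product counts all its forms, free or not

1. Treat the fall of substrate as a plain exponential, a rough picture, with rate constant k. The midnight reading at 0.500 min gives k = 4.08 min⁻¹. The noon reading at 2.00 min gives a slower 2.30 min⁻¹, though it is a noisy one. These are my two ends.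

2. Call d the share of the charge turned into product per unit time. Midnight product at 50.0 min gives, as an average up to that reading, d = 0.0106 min⁻¹.

3. With k and d held constant, intermediate peaks where feed equals drain, at the crossing time T = ln(k/d)/k. Substrate left is then d/k, and product about d times T.

4. So the crossing loss L, which is d times the sum of T and the inverse of k, is what the peak falls short of the full charge.

5. With this d, the fast end gives T = 1.46 min and L = 1.81%, a reckoned ceiling of 98.2%. The slow end gives T = 2.34 min and L = 2.94%, a reckoned floor of 97.1%.

6. The forecast says 2 min and 96.5%, by the same rule: “The peak comes where substrate feed equals drain”. Its time lies inside my bracket, but its height lies below my floor.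

    substrate + coupling partner → intermediate (k = 0.750 M⁻¹ s⁻¹)
    second reagent + intermediate → product (k = 0.400 M⁻¹ s⁻¹)
    solid second reagent ⇌ second reagent, rate k3*(cs3 - [second reagent]) while solid is left; crystals form when [second reagent] > cs3 (solubility = 12.0 mM, k = 0.00320 s⁻¹)
    second reagent + product ⇌ idle adduct, settled at all times (K = 4.10 M⁻¹)

The flask peaks at 1.87 min with 97.6% of intermediate. It then holds 0.597% substrate and 1.83% product, a crossing loss of 2.43%, between my 1.81% and 2.94%. Now take a flask with 0.50 M substrate, its equivalents and loadings held. Scaling the slow k by concentration gives 5.76 min⁻¹, and its 40.5% product at 1.5 h, all forms counted, gives an average d = 0.00450 min⁻¹. Then T = 1.24 min and L = 0.638%, a reckoned peak of 99.4%. That flask's highest intermediate stands at 99.4%.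

All runs were computed for an exercise, noise included.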